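**Strategy**

Ring A is cut at the C3–C4 bond (labdane numbering). The fragment that remains is ring B, C5–C10 with the C8 methyl as a 2-methylcyclohexenone: (S)-carvone, whose isopropenyl group is C4 with one methyl and whose α′-carbon becomes the quaternary C10. In a single operation, hydrogen-atom transfer to the isopropenyl group creates the second C4 methyl and a tertiary C4 radical, which closes ring A onto a C3 aldehyde; this forms the gem-dimethyl carbon, the C3 carbinol and the trans-decalin. The precursor is the carvone-derived enone bearing on C10 a methyl group and, anti to the isopropenyl group, a 3-oxopropyl chain.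

Key step: step 4

Remark 1: labdane numbering is used for all decalin compounds; "upper face" is the face carrying H5, "lower face" the face carrying the C10 methyl (C20).
Remark 2: the key step is expected to give mainly the equatorial (3R) alcohol; a minor 3S epimer, if formed, is carried along and converges at ketone 25.

**Route**

Step 1
Reactants: 1 (S)-carvone; 2 iodomethane
Product: 4 6-methylcarvone (C6 epimers; trans major), via lithium dienolate 3 (not isolated)
Conditions: LiN(iPr)2, THF, −78 °C; MeI, −78 → 0 °C
Reagents that add atoms: iodomethane (CI)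
Why: Kinetic deprotonation at the α′-carbon (the later C10) gives the cross-conjugated lithium dienolate, whose C-methylation (enolate alkylation) installs C20; the new centre forms as an epimer mixture that is erased by re-enolization in step 2.

Step 2
Reactants: 4 6-methylcarvone; 5 propargyl bromide
Product: 7 6-methyl-6-propargylcarvone, via lithium enolate 6 (not isolated)
Conditions: LiN(iPr)2, THF, −78 → −20 °C; propargyl bromide, −78 °C → rt
Reagents that add atoms: propargyl bromide (C#CCBr)
Why: Enolate alkylation in which the fully substituted α′-enolate is attacked by the reactive propargylic bromide on the face opposite the neighbouring isopropenyl group, so the quaternary C10 is set with the three-carbon chain anti and the methyl syn to the isopropenyl group, as established for allylation of 6-methylcarvone.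

Step 3
Reactants: 7 6-methyl-6-propargylcarvone
Product: 9 keto aldehyde, via alkenylborane 8 (not isolated)
Conditions: Cy2BH, THF, 0 °C; then 30% H2O2, aq. NaOAc, 0 °C → rt
Reagents that add atoms: hydrogen peroxide (OO)
Why: Anti-Markovnikov hydration by hydroboration–oxidation, in which the hindered dialkylborane adds to the terminal alkyne much faster than to the 1,1-disubstituted alkene or the hindered conjugated ketone, and weakly basic peroxide oxidizes the alkenylborane to the aldehyde without Weitz–Scheffer epoxidation of the enone; no stereocentre is formed.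

Step 4
Reactants: 9 keto aldehyde
Product: 10 3-hydroxy decalin enone
Conditions: Fe(acac)3 (30 mol %), PhSiH3, THF/i-PrOH, 60 °C, Ar
Reagents that add atoms: none
Why: The iron hydride formed from Fe(acac)3 and PhSiH3 transfers a hydrogen atom to the CH2 terminus of the electron-rich 1,1-disubstituted alkene, which becomes the second C4 methyl and leaves a tertiary C4 radical; this radical adds to the aldehyde carbon C3, and the alkoxy radical is reduced by divalent iron (or quenched by hydrogen transfer) before it can fragment back, the proton coming from the alcohol. The closest known reaction type is the iron-hydride hydrogen-atom-transfer (Mukaiyama-type) radical cyclization of alkenes onto tethered ketones, and 6-exo addition of alkyl radicals to aldehydes is established in tin hydride chemistry. Ring A closes in the 6-exo-trig mode at the carbonyl group through a chair transition state in which the chain on C10 and the radical centre on C5 are both equatorial on ring B, so the trans ring fusion follows from the C5 and C10 centres set in steps 1 and 2. The one new stereocentre, C3, is controlled by this chair, which places the C–O bond equatorial on the lower face (3R); the outcome is not critical because C3 later passes through ketone 25. The step needs hydrogen-atom transfer to the isopropenyl group in preference to the C7=C8 enone, which the nucleophilic iron hydride secures because it reacts much faster with the electron-rich disubstituted alkene than with the electron-poor trisubstituted enone, and the C4 radical can reach the enone only through a four-membered or strained bridged ring. Isopropanol in place of ethanol keeps hemiacetal formation of the aldehyde low.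

Step 5
Reactants: 10 3-hydroxy decalin enone
Product: 11 3-pivaloyloxy decalin enone
Conditions: PivCl, pyridine, DMAP (cat.), CH2Cl2, 40 °C
Reagents that add atoms: pivaloyl chloride (CC(C)(C)C(=O)Cl)
Why: DMAP-catalysed acylation masks the C3 hydroxyl as a hindered pivalate that withstands alkaline peroxide, hydrazine and the hot orthoester step and is removed without an extra operation by the hydride reduction of step 9; no stereocentre changes.

Step 6
Reactants: 11 3-pivaloyloxy decalin enone
Product: 12 7,8-epoxy ketone
Conditions: 30% H2O2, NaOH (aq), MeOH, 0 °C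
Reagents that add atoms: hydrogen peroxide (OO)
Why: Weitz–Scheffer nucleophilic epoxidation in which hydroperoxide adds axially to C7 on the upper face (that of H5, away from the C10 methyl), as in the trans-selective epoxidation of carvone, so that ring closure fixes C7 and C8 with the epoxide oxygen on the upper face.

Step 7
Reactants: 12 7,8-epoxy ketone
Product: 14 allylic alcohol (7-hydroxy-8(9)-ene), via epoxy hydrazone 13 (not isolated)
Conditions: N2H4·H2O, AcOH, MeOH, 0 °C → rt
Reagents that add atoms: none
Why: Wharton transposition, in which the hydrazone opens the epoxide to a vinyl diazene that loses nitrogen and gives the C8=C9 alkene and the C7 alcohol, whose configuration (hydroxyl pseudo-axial on the upper face) is retained from the epoxide.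

Step 8
Reactants: 14 allylic alcohol; 15 triethyl orthoacetate
Product: 17 ethyl ester with the C9 acetic side chain, via mixed ketene acetal 16 (not isolated)
Conditions: MeC(OEt)3, EtCO2H (cat.), xylene, 140 °C (−EtOH)
Reagents that add atoms: triethyl orthoacetate (CC(OCC)(OCC)OCC)
Why: Johnson–Claisen rearrangement, in which the ketene acetal on the pseudo-axial C7 oxygen rearranges suprafacially ([3,3]) and delivers C11 to the upper face of C9, which sets C9 with the side chain anti to the C10 methyl and moves the alkene to C7=C8.

Step 9
Reactants: 17 ethyl ester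
Product: 18 3,12-diol
Conditions: LiAlH4, THF, 0 °C → reflux
Reagents that add atoms: none
Why: Hydride reduction converts the ethyl ester into the primary C12 alcohol and cleaves the pivalate in the same operation, and no stereocentre is touched.

Step 10
Reactants: 18 3,12-diol
Product: 19 12-iodide
Conditions: I2, PPh3, imidazole, CH2Cl2, 0 °C
Reagents that add atoms: iodine (II)
Why: Appel-type iodination (Garegg–Samuelsson conditions) converts only the unhindered primary C12 alcohol, the equatorial neopentyl C3 alcohol being unreactive at 0 °C, and at this stage C8 carries no hydroxyl that could close a cyclic ether onto C12.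

Step 11
Reactants: 19 12-iodide; 20 lithium acetylide ethylenediamine complex
Product: 21 terminal alkyne
Conditions: LiC≡CH·H2NCH2CH2NH2 (excess), DMSO, rt
Reagents that add atoms: lithium acetylide ethylenediamine complex ([Li+].[C-]#C.NCCN)
Why: SN2 alkylation of the acetylide by the primary iodide in DMSO adds C13 and C14 as a terminal alkyne, the remote C3 alkoxide formed by the excess reagent being inert; no stereocentre is formed.

Step 12
Reactants: 21 terminal alkyne
Product: 22 bromohydrin
Conditions: NBS, THF/H2O, 0 °C, dark
Reagents that add atoms: N-bromosuccinimide (O=C1CCC(=O)N1Br); water (O)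
Why: Bromohydrin formation (electrophilic anti addition), in which the reversibly formed bromonium ion of the trisubstituted C7=C8 alkene is opened by water at the tertiary C8 in the trans-diaxial (Fürst–Plattner) and Markovnikov sense, as in hypobromous acid addition to 5-ene steroids, which puts bromine axial on the upper face of C7 and the hydroxyl axial on the lower face of C8, anti to the axial C9 side chain (which for that reason cannot take part), while the terminal alkyne reacts far more slowly.

Step 13
Reactants: 22 bromohydrin
Product: 24 3,8-diol, via lower-face 7,8-epoxide 23 (not isolated)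
Conditions: LiBHEt3, THF, 0 °C → reflux
Reagents that add atoms: none
Why: Hydride reduction, in which the C8 alkoxide displaces the antiperiplanar C7 bromide and LiBHEt3 opens the resulting epoxide at the secondary C7 in the trans-diaxial sense, as it does with 1-methylcyclohexene oxide (direct reduction of the C–Br bond leads to the same product), so the axial tertiary C8 alcohol is kept.

Step 14
Reactants: 24 3,8-diol
Product: 25 3-ketone
Conditions: Dess–Martin periodinane, NaHCO3, CH2Cl2, rt
Reagents that add atoms: none
Why: Dess–Martin oxidation converts the secondary C3 alcohol into the ketone and leaves the tertiary C8 alcohol and the alkyne untouched, which clears the C3 centre so that it can be reset.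

Step 15
Reactants: 25 3-ketone
Product: 26 axial 3-alcohol (3-epimer of 24)
Conditions: LiBH(s-Bu)3, THF, −78 → 0 °C
Reagents that add atoms: none
Why: Reduction with a bulky hydride, which avoids the axial approach and attacks the C3 ketone from the equatorial direction, giving the axial alcohol on the upper face, as known for 4,4-dimethyl-3-keto decalins and triterpenoids.

Step 16
Reactants: 26 axial 3-alcohol; 27 trimethylaluminium; 28 paraformaldehyde
Product: 30 E allylic alcohol (3,8,15-triol), via alkenylalane 29 (not isolated)
Conditions: Me3Al, Cp2ZrCl2 (25 mol %), CH2Cl2, 0 °C → rt; then n-BuLi, THF, −78 °C; (CH2O)n, → rt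
Reagents that add atoms: trimethylaluminium (C[Al](C)C); paraformaldehyde (C=O)
Why: Negishi zirconium-catalysed carboalumination adds methyl and aluminium syn across the terminal alkyne with methyl on the internal carbon C13, and the derived alanate is trapped by formaldehyde with retention, as in the classical route to geraniol, giving the E trisubstituted allylic alcohol while the two hydroxyls ride through as aluminium alkoxides.

Step 17
Reactants: 30 E allylic alcohol
Product: 31 (13R,14R)-epoxy alcohol
Conditions: Ti(OiPr)4 (cat.), D-(−)-diethyl tartrate (cat.), t-BuOOH, 4 Å MS, CH2Cl2, −20 °C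
Reagents that add atoms: tert-butyl hydroperoxide (CC(C)(C)OO)
Why: Sharpless asymmetric epoxidation under reagent control, in which D-(−)-tartrate directs oxygen to the face of the E allylic alcohol that gives the (13R,14R)-epoxide (the mirror sense of the (2S,3S)-epoxide formed from geraniol with L-(+)-tartrate), and the trans-diaxial C8 hydroxyl cannot reach C13 to open it.

Step 18
Reactants: 31 epoxy alcohol
Product: 32 epoxy dibromide
Conditions: CBr4, PPh3, 2,6-lutidine, CH2Cl2, 0 → 40 °C
Reagents that add atoms: carbon tetrabromide (BrC(Br)(Br)Br)
Why: Appel bromination at both non-tertiary alcohols, in which the primary C15 alcohol gives the epoxy bromide and the axial neopentyl C3 alkoxyphosphonium ion is displaced by bromide with inversion (SN2), placing bromine equatorial on the lower face (3R) as known for axial 3-hydroxy-4,4-dimethyl decalins, while the hindered tertiary C8 alcohol does not react.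

Step 19
Reactants: 32 epoxy dibromide
Product: 34 (3R,5S,8R,9R,10R,13R)-3-bromolabd-14-ene-8,13-diol (target), via epoxy iodide 33 (not isolated)
Conditions: NaI, Zn, EtOH, reflux
Reagents that add atoms: none
Why: Finkelstein exchange followed by zinc-induced reductive β-elimination of the 2,3-epoxy halide opens the epoxide to the tertiary allylic alcohol with the C13–O bond untouched, so C13 stays R, and the secondary neopentyl C3 bromide is inert to iodide and zinc.

**Compound list**

1 | (S)-(+)-carvone, (5S)-2-methyl-5-(prop-1-en-2-yl)cyclohex-2-en-1-one | O=C1C(C)=CC[C@H](C(C)=C)C1 | starting material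
2 | iodomethane | CI | starting material
3 | lithium dienolate of carvone (O–Li on C1, C1=C6 and C2=C3; not isolated) | [Li]OC1=C[C@@H](C(C)=C)CC=C1C | intermediate
4 | 6-methylcarvone, major (5S,6R) isomer with methyl trans to isopropenyl, used together with its C6 epimer | O=C1C(C)=CC[C@H](C(C)=C)[C@H]1C | intermediate
5 | propargyl bromide (3-bromoprop-1-yne) | C#CCBr | starting material
6 | lithium enolate of 6-methylcarvone (C1=C6; not isolated) | [Li]OC1=C(C)[C@@H](C(C)=C)CC=C1C | intermediate
7 | (5R,6R)-2,6-dimethyl-5-(prop-1-en-2-yl)-6-(prop-2-yn-1-yl)cyclohex-2-en-1-one (propargyl trans to isopropenyl) | C#CC[C@@]1(C)C(=O)C(C)=CC[C@@H]1C(C)=C | intermediate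
8 | (E)-alkenyl(dicyclohexyl)borane from 7 (not isolated) | B(/C=C/C[C@@]1(C)C(=O)C(C)=CC[C@@H]1C(C)=C)(C2CCCCC2)C3CCCCC3 | intermediate
9 | keto aldehyde, 3-[(1R,6R)-1,3-dimethyl-2-oxo-6-(prop-1-en-2-yl)cyclohex-3-en-1-yl]propanal | O=CCC[C@@]1(C)C(=O)C(C)=CC[C@@H]1C(C)=C | intermediate
10 | 3-hydroxy decalin enone, (3R,5R,10R)-3-hydroxy-11,12,13,14,15,16-hexanorlabd-7-en-9-one [(4aR,6R,8aR)-6-hydroxy-2,5,5,8a-tetramethyl-4a,5,6,7,8,8a-hexahydronaphthalen-1(4H)-one]; trans-fused, 3-OH equatorial on the lower face | O=C1[C@]2(C)CC[C@@H](O)C(C)(C)[C@H]2CC=C1C | intermediate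
11 | 3-pivalate of 10 | O=C1[C@]2(C)CC[C@@H](OC(=O)C(C)(C)C)C(C)(C)[C@H]2CC=C1C | intermediate
12 | 7,8-epoxy-3-pivaloyloxy-11,12,13,14,15,16-hexanorlabdan-9-one, epoxide oxygen on the upper face | O=C1[C@]2(C)CC[C@@H](OC(=O)C(C)(C)C)C(C)(C)[C@H]2C[C@@H]3O[C@]13C | intermediate
13 | hydrazone of 12 at C9 (not isolated) | NN=C1[C@]2(C)CC[C@@H](OC(=O)C(C)(C)C)C(C)(C)[C@H]2C[C@@H]3O[C@]13C | intermediate
14 | 3-pivaloyloxy-11,12,13,14,15,16-hexanorlabd-8-en-7-ol, 7-OH on the upper face | CC1=C[C@]2(C)CC[C@@H](OC(=O)C(C)(C)C)C(C)(C)[C@H]2C[C@@H]1O | intermediate
15 | triethyl orthoacetate | CC(OCC)(OCC)OCC | starting material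
16 | mixed ketene acetal of 14 (C7–O–C(=CH2)OEt; not isolated) | CC1=C[C@]2(C)CC[C@@H](OC(=O)C(C)(C)C)C(C)(C)[C@H]2C[C@@H]1OC(=C)OCC | intermediate
17 | ethyl 3-pivaloyloxy-13,14,15,16-tetranorlabd-7-en-12-oate, C9 side chain on the upper face (axial), 9-H on the lower face | CCOC(=O)C[C@@H]1[C@]2(C)CC[C@@H](OC(=O)C(C)(C)C)C(C)(C)[C@H]2CC=C1C | intermediate
18 | 13,14,15,16-tetranorlabd-7-ene-3,12-diol (3-OH equatorial, configuration as in 17) | OCC[C@@H]1[C@]2(C)CC[C@@H](O)C(C)(C)[C@H]2CC=C1C | intermediate
19 | 12-iodo-13,14,15,16-tetranorlabd-7-en-3-ol | ICC[C@@H]1[C@]2(C)CC[C@@H](O)C(C)(C)[C@H]2CC=C1C | intermediate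
20 | lithium acetylide ethylenediamine complex | [Li+].[C-]#C.NCCN | starting material
21 | 15,16-dinorlabd-7-en-13-yn-3-ol | C#CCC[C@@H]1[C@]2(C)CC[C@@H](O)C(C)(C)[C@H]2CC=C1C | intermediate
22 | 7-bromo-15,16-dinorlabd-13-yne-3,8-diol, 7-Br axial on the upper face, 8-OH axial on the lower face, C17 equatorial | C#CCC[C@@H]1[C@]2(C)CC[C@@H](O)C(C)(C)[C@H]2C[C@H](Br)[C@@]1(C)O | intermediate
23 | 7,8-epoxy-15,16-dinorlabd-13-yn-3-ol, epoxide oxygen on the lower face (not isolated) | C#CCC[C@@H]1[C@]2(C)CC[C@@H](O)C(C)(C)[C@H]2C[C@H]3O[C@@]13C | intermediate
24 | 15,16-dinorlabd-13-yne-3,8-diol, 3-OH equatorial, 8-OH axial on the lower face | C#CCC[C@@H]1[C@]2(C)CC[C@@H](O)C(C)(C)[C@H]2CC[C@@]1(C)O | intermediate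
25 | 8-hydroxy-15,16-dinorlabd-13-yn-3-one | C#CCC[C@@H]1[C@]2(C)CCC(=O)C(C)(C)[C@H]2CC[C@@]1(C)O | intermediate
26 | 15,16-dinorlabd-13-yne-3,8-diol with the 3-OH axial on the upper face (3-epimer of 24) | C#CCC[C@@H]1[C@]2(C)CC[C@H](O)C(C)(C)[C@H]2CC[C@@]1(C)O | intermediate
27 | trimethylaluminium | C[Al](C)C | starting material
28 | paraformaldehyde (shown as the monomer) | C=O | starting material
29 | (E)-alkenyl(dimethyl)alane from 26, hydroxyls as dimethylaluminium alkoxides (not isolated) | C[Al](C)/C=C(\C)CC[C@@H]1[C@]2(C)CC[C@H](O[Al](C)C)C(C)(C)[C@H]2CC[C@@]1(C)O[Al](C)C | intermediate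
30 | (13E)-labd-13-ene-3,8,15-triol, 3-OH axial (upper face), 8-OH axial (lower face) | OC/C=C(\C)CC[C@@H]1[C@]2(C)CC[C@H](O)C(C)(C)[C@H]2CC[C@@]1(C)O | intermediate
31 | (13R,14R)-13,14-epoxylabdane-3,8,15-triol, ring configuration as in 30 | OC[C@H]1O[C@]1(C)CC[C@@H]2[C@]3(C)CC[C@H](O)C(C)(C)[C@H]3CC[C@@]2(C)O | intermediate
32 | 3,15-dibromo-13,14-epoxylabdan-8-ol, 3-Br equatorial on the lower face (3R), epoxide configured as in 31 | BrC[C@H]1O[C@]1(C)CC[C@@H]2[C@]3(C)CC[C@@H](Br)C(C)(C)[C@H]3CC[C@@]2(C)O | intermediate
33 | 3-bromo-13,14-epoxy-15-iodolabdan-8-ol, configured as 32 (not isolated) | IC[C@H]1O[C@]1(C)CC[C@@H]2[C@]3(C)CC[C@@H](Br)C(C)(C)[C@H]3CC[C@@]2(C)O | intermediate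
34 | (3R,5S,8R,9R,10R,13R)-3-bromolabd-14-ene-8,13-diol | C=C[C@](C)(O)CC[C@@H]1[C@]2(C)CC[C@@H](Br)C(C)(C)[C@H]2CC[C@@]1(C)O | target

**Count**

Total steps: 19. Longest linear sequence: 19 steps, from (S)-carvone.

**Steps most likely to fail**

Step 4 (key step). Addition of the tertiary radical to the aldehyde is reversible, so β-scission of the alkoxy radical followed by simple reduction of the isopropenyl group may outrun ring closure. Hydrogen-atom transfer to the enone is a second drain. The fallback sets out from 9 and generates the same radical by known halide chemistry. Markovnikov addition of HBr (HBr in AcOH, CH2Cl2, 0 °C), known for the isopropenyl group of carvone, should give the tertiary bromide F1. Slow addition of Bu3SnH with AIBN in benzene at 80 °C should then form the C4 radical, which closes 6-exo onto the aldehyde, the alkoxy radical being quenched at once by the stannane. This comes back to the route at 10.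

Step 18. Substitution at the neopentyl C3 is slow, and the forcing conditions and long exposure it needs may let bromide open the trisubstituted epoxide or let the epoxy bromide decompose. The fallback sets out from 26 and separates the two brominations. Appel bromination of 26 alone (CBr4, PPh3, CH2Cl2) should give the 3-bromo alkyne F4 before any epoxide exists. Carboalumination and formaldehyde trapping as in step 16 should give the bromo allylic alcohol F5. Sharpless epoxidation as in step 17 should give the bromo epoxy alcohol F6. I2, PPh3 and imidazole then convert its primary alcohol into the epoxy iodide, which is 33, where the route is rejoined just before the zinc treatment that gives 34.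

Step 7. Condensation of hydrazine with the C9 ketone, which lies between the quaternary C10 and the fully substituted epoxide carbon C8, may be too slow. Hydrazine could then open the epoxide at C7, or the vinyl diazene could decay along other paths. The fallback sets out from 12 and uses a radical fragmentation instead. NaBH4 with CeCl3·7H2O in MeOH at 0 °C should reduce the ketone to the epoxy alcohol F2; either C9 epimer serves. 1,1′-Thiocarbonyldiimidazole with DMAP in toluene at 100 °C should give the imidazolyl thiocarbonate F3. Bu3SnH and AIBN in refluxing toluene should generate the C9 radical, which opens the adjacent epoxide at the C8–O bond, and hydrogen transfer to the C7 alkoxy radical gives 14 (a Barton–McCombie-type epoxide fragmentation), where the route is rejoined.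

**Further compounds**

F1 | step 4 | 3-[(1R,6S)-6-(2-bromopropan-2-yl)-1,3-dimethyl-2-oxocyclohex-3-en-1-yl]propanal (tertiary bromide) | O=CCC[C@@]1(C)C(=O)C(C)=CC[C@@H]1C(C)(C)Br
F2 | step 7 | 7,8-epoxy-3-pivaloyloxy-11,12,13,14,15,16-hexanorlabdan-9-ol, epoxide on the upper face, C9 configuration not fixed | OC1[C@]2(C)CC[C@@H](OC(=O)C(C)(C)C)C(C)(C)[C@H]2C[C@@H]3O[C@]13C
F3 | step 7 | O-(C9) 1H-imidazole-1-carbothioate of F2 | S=C(OC1[C@]2(C)CC[C@@H](OC(=O)C(C)(C)C)C(C)(C)[C@H]2C[C@@H]3O[C@]13C)n4ccnc4
F4 | step 18 | 3-bromo-15,16-dinorlabd-13-yn-8-ol, 3-Br equatorial on the lower face | C#CCC[C@@H]1[C@]2(C)CC[C@@H](Br)C(C)(C)[C@H]2CC[C@@]1(C)O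
F5 | step 18 | (13E)-3-bromolabd-13-ene-8,15-diol | OC/C=C(\C)CC[C@@H]1[C@]2(C)CC[C@@H](Br)C(C)(C)[C@H]2CC[C@@]1(C)O
F6 | step 18 | (13R,14R)-3-bromo-13,14-epoxylabdane-8,15-diol | OC[C@H]1O[C@]1(C)CC[C@@H]2[C@]3(C)CC[C@@H](Br)C(C)(C)[C@H]3CC[C@@]2(C)O
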